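**Plan**

- Retrosynthesis cuts, in this order: the C(sp2)–C(sp3) bond between the two trisubstituted alkenes (alkenyl iodide 16 + homoallylzinc 27), the butenolide–chain bond (4-bromofuranone 22), and in the carbocycle the two ring bonds CMe2–CH(stereocentre) and ring CH2–C(=CH2), which are made together in one annulation.
- Enabling feature: in the cyclohexane the stereogenic CH lies between the gem-dimethyl carbon and the methylidene-bearing carbon, which is flanked on its other side by a ring CH2. If the exocyclic =CH2 is read as a carboxyl carbon and the first two side-chain carbons as O–CH–CH2OH, these five carbons are a 5-(hydroxymethyl)butenolide, whose β-carbon accepts a tertiary radical and whose α-carbon then closes onto an aldehyde.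
- Forward, carbocycle first: a hydrogen-atom-transfer (HAT) radical conjugate addition/aldol annulation of 4-methylpent-4-enal with the (S)-butenolide builds the cyclohexane on the lactone, which serves as a temporary ring.
- The helpers are then removed: dehydration, zinc fragmentation of the lactone (vinyl group + acid), reduction, anti-Markovnikov iodination, and a reductive allylic transposition with loss of N2 that turns the former lactone carbonyl carbon into the exocyclic methylene.
- Chain: acetylide alkylation and methylalumination/iodination give 16; the butenolide arm 26 comes from a silyl butynyl ether by methylalumination/oxirane opening and coupling with 22; a Negishi coupling joins the halves last.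
- Stereochemistry: the single stereocentre is set in the annulation, anti to the C5 substituent of the (S)-butenolide, whose own stereocentre is destroyed in the fragmentation; both E alkenes come from syn-methylalumination and couplings with retention.

Key step: step 1

Assumption: the carbinol centre formed by the aldol in step 1 is not controlled and is drawn undefined in 3 and 4 (it is removed in step 2); compounds 1, 2, 17 and 22 are taken as catalogue materials.

**Step 1**
Reactants: 1 4-methylpent-4-enal; 2 (5S)-5-(hydroxymethyl)furan-2(5H)-one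
Product: 3 (3S,3aR,7aS)-7-hydroxy-3-(hydroxymethyl)-4,4-dimethylhexahydroisobenzofuran-1(3H)-one
Conditions: Fe(acac)3 (cat.), PhSiH3, EtOH/ethylene glycol, rt
Reagents that add atoms: none
Why: An iron hydride formed from Fe(acac)3 and PhSiH3 transfers a hydrogen atom to the terminal CH2 of the 1,1-disubstituted alkene of 1, the tertiary radical adds to the β-carbon of butenolide 2 (Giese addition), divalent iron reduces the α-acyl radical to an iron enolate, and this enolate adds to the tethered aldehyde. The closest known reaction type is the HAT-initiated radical conjugate addition–aldol (radical–polar crossover) annulation of alkene-tethered carbonyl compounds with unsaturated carbonyl acceptors, together with tertiary-radical Giese additions to 5-substituted butenolides. The cyclohexane closes by a 6-(enolexo)-exo-trig aldol addition onto the lactone, which stays as a temporary ring. The stereocentre at C3a is controlled by the C5 hydroxymethyl group of 2, which blocks one face so that the bulky radical enters anti to it; the ring fusion at C7a should be cis because the aldehyde is held on the face that carries the tether; the carbinol centre is not controlled and does not matter. The step needs hydrogen-atom transfer to the electron-rich alkene and not to the butenolide, and cross- over homo-coupling; both are secured by polarity matching of the nucleophilic tertiary radical with the electron-poor lactone, and the intramolecular aldol should outrun protonation of the enolate.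

**Step 2**
Reactants: 3 (3S,3aR,7aS)-7-hydroxy-3-(hydroxymethyl)-4,4-dimethylhexahydroisobenzofuran-1(3H)-one
Product: 5 [(3S,3aS)-4,4-dimethyl-1-oxo-1,3,3a,4,5,6-hexahydroisobenzofuran-3-yl]methyl methanesulfonate, via bis-mesylate 4 (not isolated)
Conditions: MsCl, Et3N, CH2Cl2, 0 °C; then DBU, 0 °C to rt
Reagents that add atoms: methanesulfonyl chloride, CS(=O)(=O)Cl
Why: Both hydroxyls are sulfonylated and the β-mesyloxy group is lost by E1cB elimination through the lactone enolate to give the conjugated alkylidene lactone, while the primary mesylate and the non-acidic C3a–H are untouched.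

**Step 3**
Reactants: 5 [(3S,3aS)-4,4-dimethyl-1-oxo-1,3,3a,4,5,6-hexahydroisobenzofuran-3-yl]methyl methanesulfonate
Product: 7 (6S)-6-ethenyl-5,5-dimethylcyclohex-1-ene-1-carboxylic acid, via iodomethyl lactone 6 (not isolated)
Conditions: NaI, Zn dust, DMF, 80 °C; then 1 M HCl
Reagents that add atoms: none
Why: Finkelstein exchange of the primary mesylate and zinc insertion into the C–I bond trigger β-elimination of the lactone carboxylate (reductive fragmentation of a β-acyloxy iodide, the reverse of an iodolactonisation), which releases the vinyl group and the acid and erases the stereocentre of the chiral starting lactone.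

**Step 4**
Reactants: 7 (6S)-6-ethenyl-5,5-dimethylcyclohex-1-ene-1-carboxylic acid
Product: 8 [(6S)-6-ethenyl-5,5-dimethylcyclohex-1-en-1-yl]methanol
Conditions: LiAlH4, Et2O, 0 °C to rt
Reagents that add atoms: none
Why: LiAlH4 reduces the conjugated carboxylic acid in 1,2-fashion to the primary allylic alcohol without touching the isolated alkenes or the non-acidic stereocentre.

**Step 5**
Reactants: 8 [(6S)-6-ethenyl-5,5-dimethylcyclohex-1-en-1-yl]methanol
Product: 10 [(6S)-6-(2-iodoethyl)-5,5-dimethylcyclohex-1-en-1-yl]methanol, via bis(disiamylboryl) adduct 9 (not isolated)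
Conditions: disiamylborane [(3-methylbutan-2-yl)2BH, from BH3·THF and 2-methylbut-2-ene], THF, 0 °C to rt; then I2, NaOMe, MeOH, 0 °C to rt
Reagents that add atoms: iodine, [I][I]
Why: Hydroboration with the bulky dialkylborane is selective for the monosubstituted vinyl group and places boron at the terminus, and base-induced iodinolysis cleaves the primary C–B bond to the iodide (hydroboration–iodination) while the borinate on oxygen is methanolysed.

**Step 6**
Reactants: 10 [(6S)-6-(2-iodoethyl)-5,5-dimethylcyclohex-1-en-1-yl]methanol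
Product: 13 (2S)-2-(2-iodoethyl)-1,1-dimethyl-3-methylidenecyclohexane, via N-alkyl sulfonylhydrazine 11 (not isolated), via allylic diazene 12 (not isolated)
Conditions: 2-nitrobenzenesulfonylhydrazide, PPh3, DEAD, THF, −30 °C to rt
Reagents that add atoms: none
Why: Mitsunobu displacement of the primary allylic alcohol by the sulfonylhydrazide, loss of the sulfinic acid and retro-ene (sigmatropic) loss of N2 from the allylic diazene deliver hydrogen to the ring CH and move the alkene into the exocyclic position (reductive 1,3-transposition of an allylic alcohol).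

**Step 7**
Reactants: 13 (2S)-2-(2-iodoethyl)-1,1-dimethyl-3-methylidenecyclohexane
Product: 14 (2S)-2-(but-3-yn-1-yl)-1,1-dimethyl-3-methylidenecyclohexane
Conditions: lithium acetylide–ethylenediamine complex, DMSO, rt
Reagents that add atoms: lithium acetylide–ethylenediamine complex, [Li+].[C-]#C.NCCN
Why: SN2 alkylation of lithium acetylide by the unhindered primary iodide in DMSO.

**Step 8**
Reactants: 14 (2S)-2-(but-3-yn-1-yl)-1,1-dimethyl-3-methylidenecyclohexane
Product: 16 (2S)-2-[(3E)-4-iodo-3-methylbut-3-en-1-yl]-1,1-dimethyl-3-methylidenecyclohexane, via alkenyl(dimethyl)alane 15 (not isolated)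
Conditions: Me3Al, Cp2ZrCl2 (cat.), CH2Cl2, rt; then I2, THF, −30 °C
Reagents that add atoms: trimethylaluminium, C[Al](C)C; iodine, [I][I]
Why: Zirconium-catalysed syn-methylalumination (Negishi carboalumination) of the terminal alkyne puts methyl on the internal carbon and aluminium on the terminus, and iodinolysis with retention gives the E alkenyl iodide; the 1,1-disubstituted exocyclic alkene does not react.

**Step 9**
Reactants: 17 tert-butyl(but-3-yn-1-yloxy)dimethylsilane
Product: 20 (3E)-6-[(tert-butyldimethylsilyl)oxy]-4-methylhex-3-en-1-ol, via alkenyl(dimethyl)alane 18 (not isolated), via lithium alkenylaluminate 19 (not isolated)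
Conditions: Me3Al, Cp2ZrCl2 (cat.), (CH2Cl)2, rt; volatiles removed; n-BuLi, THF/hexane, −78 °C; oxirane, −78 °C to rt
Reagents that add atoms: trimethylaluminium, C[Al](C)C; oxirane, C1CO1
Why: The same syn-methylalumination sets the E trisubstituted alkene, and the alkenylaluminate formed with n-BuLi opens oxirane with retention of alkene geometry to give the homoallylic alcohol.

**Step 10**
Reactants: 20 (3E)-6-[(tert-butyldimethylsilyl)oxy]-4-methylhex-3-en-1-ol
Product: 21 tert-butyl{[(3E)-6-iodo-3-methylhex-3-en-1-yl]oxy}dimethylsilane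
Conditions: I2, PPh3, imidazole, CH2Cl2, 0 °C to rt
Reagents that add atoms: iodine, [I][I]
Why: Appel-type iodination of the primary alcohol under conditions that leave the silyl ether intact.

**Step 11**
Reactants: 21 tert-butyl{[(3E)-6-iodo-3-methylhex-3-en-1-yl]oxy}dimethylsilane; 22 4-bromofuran-2(5H)-one
Product: 24 4-{(3E)-6-[(tert-butyldimethylsilyl)oxy]-4-methylhex-3-en-1-yl}furan-2(5H)-one, via homoallylzinc iodide 23 (not isolated)
Conditions: Zn dust, LiCl, THF, 40 °C; then 22, Pd(PPh3)4 (cat.), THF, rt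
Reagents that add atoms: none
Why: Zinc insertion into the primary iodide and Negishi coupling of the homoallylzinc iodide with the β-bromobutenolide under zerovalent palladium catalysis install the 4-substituted furanone.

**Step 12**
Reactants: 24 4-{(3E)-6-[(tert-butyldimethylsilyl)oxy]-4-methylhex-3-en-1-yl}furan-2(5H)-one
Product: 25 4-[(3E)-6-hydroxy-4-methylhex-3-en-1-yl]furan-2(5H)-one
Conditions: HF·pyridine, THF/pyridine, 0 °C to rt
Reagents that add atoms: none
Why: Fluoride-mediated cleavage of the silyl ether under buffered, non-basic conditions that spare the butenolide.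

**Step 13**
Reactants: 25 4-[(3E)-6-hydroxy-4-methylhex-3-en-1-yl]furan-2(5H)-one
Product: 26 4-[(3E)-6-iodo-4-methylhex-3-en-1-yl]furan-2(5H)-one
Conditions: I2, PPh3, imidazole, CH2Cl2, 0 °C
Reagents that add atoms: iodine, [I][I]
Why: Appel-type iodination of the primary alcohol; the butenolide and the trisubstituted alkene are inert.

**Step 14**
Reactants: 26 4-[(3E)-6-iodo-4-methylhex-3-en-1-yl]furan-2(5H)-one; 16 (2S)-2-[(3E)-4-iodo-3-methylbut-3-en-1-yl]-1,1-dimethyl-3-methylidenecyclohexane
Product: 28 4-{(3E,7E)-10-[(1S)-2,2-dimethyl-6-methylidenecyclohexyl]-4,8-dimethyldeca-3,7-dien-1-yl}furan-2(5H)-one, via homoallylzinc iodide 27 (not isolated)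
Conditions: Zn dust, LiCl, THF, 40 °C; then 16, Pd(PPh3)4 (cat.), THF, rt to 45 °C
Reagents that add atoms: none
Why: Zinc inserts into the primary C–I bond in the presence of the lactone, and Negishi coupling of the homoallylzinc iodide with the E alkenyl iodide under zerovalent palladium catalysis forms the C(sp3)–C(sp2) bond with retention of alkene geometry and completes the skeleton.

**Compound list**

1 | 4-methylpent-4-enal | C=C(C)CCC=O | starting material
2 | (5S)-5-(hydroxymethyl)furan-2(5H)-one | O=C1C=C[C@@H](CO)O1 | starting material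
3 | (3S,3aR,7aS)-7-hydroxy-3-(hydroxymethyl)-4,4-dimethylhexahydroisobenzofuran-1(3H)-one (cis-fused, C7 undefined) | O=C1O[C@H](CO)[C@@H]2[C@H]1C(O)CCC2(C)C | intermediate
4 | (3S,3aR,7aS)-4,4-dimethyl-7-(methylsulfonyloxy)-3-[(methylsulfonyloxy)methyl]hexahydroisobenzofuran-1(3H)-one | O=C1O[C@H](COS(C)(=O)=O)[C@@H]2[C@H]1C(OS(C)(=O)=O)CCC2(C)C | intermediate (not isolated)
5 | [(3S,3aS)-4,4-dimethyl-1-oxo-1,3,3a,4,5,6-hexahydroisobenzofuran-3-yl]methyl methanesulfonate | O=C1O[C@H](COS(C)(=O)=O)[C@@H]2C1=CCCC2(C)C | intermediate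
6 | (3S,3aS)-3-(iodomethyl)-4,4-dimethyl-3a,4,5,6-tetrahydroisobenzofuran-1(3H)-one | O=C1O[C@H](CI)[C@@H]2C1=CCCC2(C)C | intermediate (not isolated)
7 | (6S)-6-ethenyl-5,5-dimethylcyclohex-1-ene-1-carboxylic acid | OC(=O)C1=CCCC(C)(C)[C@@H]1C=C | intermediate
8 | [(6S)-6-ethenyl-5,5-dimethylcyclohex-1-en-1-yl]methanol | OCC1=CCCC(C)(C)[C@@H]1C=C | intermediate
9 | bis(3-methylbutan-2-yl)borinate of [(6S)-6-{2-[bis(3-methylbutan-2-yl)boranyl]ethyl}-5,5-dimethylcyclohex-1-en-1-yl]methanol | CC(C)C(C)B(OCC1=CCCC(C)(C)[C@@H]1CCB(C(C)C(C)C)C(C)C(C)C)C(C)C(C)C | intermediate (not isolated)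
10 | [(6S)-6-(2-iodoethyl)-5,5-dimethylcyclohex-1-en-1-yl]methanol | OCC1=CCCC(C)(C)[C@@H]1CCI | intermediate
11 | N-{[(6S)-6-(2-iodoethyl)-5,5-dimethylcyclohex-1-en-1-yl]methyl}-2-nitrobenzenesulfonohydrazide | NN(CC1=CCCC(C)(C)[C@@H]1CCI)S(=O)(=O)c1ccccc1[N+](=O)[O-] | intermediate (not isolated)
12 | {[(6S)-6-(2-iodoethyl)-5,5-dimethylcyclohex-1-en-1-yl]methyl}diazene | N=NCC1=CCCC(C)(C)[C@@H]1CCI | intermediate (not isolated)
13 | (2S)-2-(2-iodoethyl)-1,1-dimethyl-3-methylidenecyclohexane | C=C1CCCC(C)(C)[C@@H]1CCI | intermediate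
14 | (2S)-2-(but-3-yn-1-yl)-1,1-dimethyl-3-methylidenecyclohexane | C=C1CCCC(C)(C)[C@@H]1CCC#C | intermediate
15 | {(1E)-4-[(1S)-2,2-dimethyl-6-methylidenecyclohexyl]-2-methylbut-1-en-1-yl}dimethylalane | C=C1CCCC(C)(C)[C@@H]1CC/C(C)=C/[Al](C)C | intermediate (not isolated)
16 | (2S)-2-[(3E)-4-iodo-3-methylbut-3-en-1-yl]-1,1-dimethyl-3-methylidenecyclohexane | C=C1CCCC(C)(C)[C@@H]1CC/C(C)=C/I | intermediate
17 | tert-butyl(but-3-yn-1-yloxy)dimethylsilane | C#CCCO[Si](C)(C)C(C)(C)C | starting material
18 | {(1E)-4-[(tert-butyldimethylsilyl)oxy]-2-methylbut-1-en-1-yl}dimethylalane | C[Al](C)/C=C(\C)CCO[Si](C)(C)C(C)(C)C | intermediate (not isolated)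
19 | lithium butyl{(1E)-4-[(tert-butyldimethylsilyl)oxy]-2-methylbut-1-en-1-yl}dimethylaluminate | [Li+].CCCC[Al-](C)(C)/C=C(\C)CCO[Si](C)(C)C(C)(C)C | intermediate (not isolated)
20 | (3E)-6-[(tert-butyldimethylsilyl)oxy]-4-methylhex-3-en-1-ol | OCC/C=C(\C)CCO[Si](C)(C)C(C)(C)C | intermediate
21 | tert-butyl{[(3E)-6-iodo-3-methylhex-3-en-1-yl]oxy}dimethylsilane | ICC/C=C(\C)CCO[Si](C)(C)C(C)(C)C | intermediate
22 | 4-bromofuran-2(5H)-one | O=C1C=C(Br)CO1 | starting material
23 | {(3E)-6-[(tert-butyldimethylsilyl)oxy]-4-methylhex-3-en-1-yl}zinc iodide | I[Zn]CC/C=C(\C)CCO[Si](C)(C)C(C)(C)C | intermediate (not isolated)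
24 | 4-{(3E)-6-[(tert-butyldimethylsilyl)oxy]-4-methylhex-3-en-1-yl}furan-2(5H)-one | O=C1C=C(CC/C=C(\C)CCO[Si](C)(C)C(C)(C)C)CO1 | intermediate
25 | 4-[(3E)-6-hydroxy-4-methylhex-3-en-1-yl]furan-2(5H)-one | O=C1C=C(CC/C=C(\C)CCO)CO1 | intermediate
26 | 4-[(3E)-6-iodo-4-methylhex-3-en-1-yl]furan-2(5H)-one | O=C1C=C(CC/C=C(\C)CCI)CO1 | intermediate
27 | {(3E)-3-methyl-6-(5-oxo-2,5-dihydrofuran-3-yl)hex-3-en-1-yl}zinc iodide | O=C1C=C(CC/C=C(\C)CC[Zn]I)CO1 | intermediate (not isolated)
28 | 4-{(3E,7E)-10-[(1S)-2,2-dimethyl-6-methylidenecyclohexyl]-4,8-dimethyldeca-3,7-dien-1-yl}furan-2(5H)-one | C=C1CCCC(C)(C)[C@@H]1CC/C(C)=C/CC/C(C)=C/CCC1=CC(=O)OC1 | target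

**Summary**

Total step count: 14. Longest linear sequence: 9 (steps 1 to 8, then step 14).

**Steps most likely to fail**

Step 1. What may go wrong: protonation of the iron enolate, or hydride reduction of the aldehyde, before the aldol closure, so that only the open conjugate adduct forms. Fallback (sets out from 1 and 2, returns at 5): the two bonds are made in two operations with the aldehyde masked. Acetalisation of 1 (HC(OMe)3, PPTS, MeOH) gives 5,5-dimethoxy-2-methylpent-1-ene F1. HAT-initiated Giese coupling of F1 with 2 (Fe(acac)3, PhSiH3, EtOH) should give, again anti to the hydroxymethyl group, (4R,5S)-4-(5,5-dimethoxy-2-methylpentan-2-yl)-5-(hydroxymethyl)oxolan-2-one F2. LiN(i-Pr)2 (2.2 equiv) and Me3SiCl convert F2 into the O-silylated silyl ketene acetal {[(2S,3R)-3-(5,5-dimethoxy-2-methylpentan-2-yl)-5-(trimethylsilyloxy)-2,3-dihydrofuran-2-yl]methoxy}trimethylsilane F3. With TiCl4 in CH2Cl2 at −78 °C, F3 should close the cyclohexane by a Mukaiyama aldol-type addition to the acetal and, after aqueous acid work-up, give (3S,3aR,7aS)-3-(hydroxymethyl)-7-methoxy-4,4-dimethylhexahydroisobenzofuran-1(3H)-one F4. DBU in toluene at 80 °C eliminates methanol to give (3S,3aS)-3-(hydroxymethyl)-4,4-dimethyl-3a,4,5,6-tetrahydroisobenzofuran-1(3H)-one F5, and MsCl/Et3N converts F5 into 5.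

Step 5. What may go wrong: incomplete iodinolysis of the hindered primary C–B bond, or attack of iodine and methoxide on the allylic alcohol and the ring alkene. Fallback (sets out from 8, returns at 10): the iodide is made by way of the alcohol with the allylic hydroxyl masked. Silylation (t-BuMe2SiCl, imidazole, DMF) gives tert-butyl{[(6S)-6-ethenyl-5,5-dimethylcyclohex-1-en-1-yl]methoxy}dimethylsilane F6. Hydroboration with disiamylborane gives tert-butyl{[(6S)-6-{2-[bis(3-methylbutan-2-yl)boranyl]ethyl}-5,5-dimethylcyclohex-1-en-1-yl]methoxy}dimethylsilane F7, which is oxidised (NaOH, H2O2) to 2-[(1S)-2-{[(tert-butyldimethylsilyl)oxy]methyl}-6,6-dimethylcyclohex-2-en-1-yl]ethan-1-ol F8. I2, PPh3 and imidazole give tert-butyl{[(6S)-6-(2-iodoethyl)-5,5-dimethylcyclohex-1-en-1-yl]methoxy}dimethylsilane F9, and HF·pyridine releases 10.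

Step 14. What may go wrong: sluggish zinc insertion or decomposition of the alkylzinc next to the base-sensitive butenolide, and protodemetalation or homocoupling in the cross-coupling. Fallback (sets out from 16, returns at 28): the chain is grown on the carbocyclic half and the butenolide is attached last. Negishi coupling of 16 with [4-(trimethylsilyl)but-3-yn-1-yl]zinc iodide F10 (from (4-iodobut-1-yn-1-yl)trimethylsilane, Zn dust, LiCl; Pd(PPh3)4) gives trimethyl{(5E)-8-[(1S)-2,2-dimethyl-6-methylidenecyclohexyl]-6-methyloct-5-en-1-yn-1-yl}silane F11. K2CO3 in MeOH gives (2S)-1,1-dimethyl-3-methylidene-2-[(3E)-3-methyloct-3-en-7-yn-1-yl]cyclohexane F12. Methylalumination (Me3Al, Cp2ZrCl2) gives {(1E,5E)-8-[(1S)-2,2-dimethyl-6-methylidenecyclohexyl]-2,6-dimethylocta-1,5-dien-1-yl}dimethylalane F13, n-BuLi the lithium butyl(alkenyl)dimethylaluminate F14, and oxirane (3E,7E)-10-[(1S)-2,2-dimethyl-6-methylidenecyclohexyl]-4,8-dimethyldeca-3,7-dien-1-ol F15. I2, PPh3 and imidazole give (2S)-2-[(3E,7E)-10-iodo-3,7-dimethyldeca-3,7-dien-1-yl]-1,1-dimethyl-3-methylidenecyclohexane F16. Its zinc reagent {(3E,7E)-10-[(1S)-2,2-dimethyl-6-methylidenecyclohexyl]-4,8-dimethyldeca-3,7-dien-1-yl}zinc iodide F17 (Zn dust, LiCl) is coupled with 22 under Pd(PPh3)4 catalysis to give 28.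

**Further compounds**

F1 | step 1 | 5,5-dimethoxy-2-methylpent-1-ene | C=C(C)CCC(OC)OC
F2 | step 1 | (4R,5S)-4-(5,5-dimethoxy-2-methylpentan-2-yl)-5-(hydroxymethyl)oxolan-2-one | O=C1O[C@H](CO)[C@H](C1)C(C)(C)CCC(OC)OC
F3 | step 1 | {[(2S,3R)-3-(5,5-dimethoxy-2-methylpentan-2-yl)-5-(trimethylsilyloxy)-2,3-dihydrofuran-2-yl]methoxy}trimethylsilane | C[Si](C)(C)OC[C@H]1OC(O[Si](C)(C)C)=C[C@@H]1C(C)(C)CCC(OC)OC
F4 | step 1 | (3S,3aR,7aS)-3-(hydroxymethyl)-7-methoxy-4,4-dimethylhexahydroisobenzofuran-1(3H)-one | O=C1O[C@H](CO)[C@@H]2[C@H]1C(OC)CCC2(C)C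
F5 | step 1 | (3S,3aS)-3-(hydroxymethyl)-4,4-dimethyl-3a,4,5,6-tetrahydroisobenzofuran-1(3H)-one | O=C1O[C@H](CO)[C@@H]2C1=CCCC2(C)C
F6 | step 5 | tert-butyl{[(6S)-6-ethenyl-5,5-dimethylcyclohex-1-en-1-yl]methoxy}dimethylsilane | CC(C)(C)[Si](C)(C)OCC1=CCCC(C)(C)[C@@H]1C=C
F7 | step 5 | tert-butyl{[(6S)-6-{2-[bis(3-methylbutan-2-yl)boranyl]ethyl}-5,5-dimethylcyclohex-1-en-1-yl]methoxy}dimethylsilane | CC(C)(C)[Si](C)(C)OCC1=CCCC(C)(C)[C@@H]1CCB(C(C)C(C)C)C(C)C(C)C
F8 | step 5 | 2-[(1S)-2-{[(tert-butyldimethylsilyl)oxy]methyl}-6,6-dimethylcyclohex-2-en-1-yl]ethan-1-ol | CC(C)(C)[Si](C)(C)OCC1=CCCC(C)(C)[C@@H]1CCO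
F9 | step 5 | tert-butyl{[(6S)-6-(2-iodoethyl)-5,5-dimethylcyclohex-1-en-1-yl]methoxy}dimethylsilane | CC(C)(C)[Si](C)(C)OCC1=CCCC(C)(C)[C@@H]1CCI
F10 | step 14 | [4-(trimethylsilyl)but-3-yn-1-yl]zinc iodide | C[Si](C)(C)C#CCC[Zn]I
F11 | step 14 | trimethyl{(5E)-8-[(1S)-2,2-dimethyl-6-methylidenecyclohexyl]-6-methyloct-5-en-1-yn-1-yl}silane | C=C1CCCC(C)(C)[C@@H]1CC/C(C)=C/CCC#C[Si](C)(C)C
F12 | step 14 | (2S)-1,1-dimethyl-3-methylidene-2-[(3E)-3-methyloct-3-en-7-yn-1-yl]cyclohexane | C=C1CCCC(C)(C)[C@@H]1CC/C(C)=C/CCC#C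
F13 | step 14 | {(1E,5E)-8-[(1S)-2,2-dimethyl-6-methylidenecyclohexyl]-2,6-dimethylocta-1,5-dien-1-yl}dimethylalane | C=C1CCCC(C)(C)[C@@H]1CC/C(C)=C/CC/C(C)=C/[Al](C)C
F14 | step 14 | lithium butyl{(1E,5E)-8-[(1S)-2,2-dimethyl-6-methylidenecyclohexyl]-2,6-dimethylocta-1,5-dien-1-yl}dimethylaluminate | [Li+].C=C1CCCC(C)(C)[C@@H]1CC/C(C)=C/CC/C(C)=C/[Al-](C)(C)CCCC
F15 | step 14 | (3E,7E)-10-[(1S)-2,2-dimethyl-6-methylidenecyclohexyl]-4,8-dimethyldeca-3,7-dien-1-ol | C=C1CCCC(C)(C)[C@@H]1CC/C(C)=C/CC/C(C)=C/CCO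
F16 | step 14 | (2S)-2-[(3E,7E)-10-iodo-3,7-dimethyldeca-3,7-dien-1-yl]-1,1-dimethyl-3-methylidenecyclohexane | C=C1CCCC(C)(C)[C@@H]1CC/C(C)=C/CC/C(C)=C/CCI
F17 | step 14 | {(3E,7E)-10-[(1S)-2,2-dimethyl-6-methylidenecyclohexyl]-4,8-dimethyldeca-3,7-dien-1-yl}zinc iodide | C=C1CCCC(C)(C)[C@@H]1CC/C(C)=C/CC/C(C)=C/CC[Zn]I
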